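**Retrosynthetic overview**
1. Target ⇐ global desilylation ⇐ Suzuki coupling of a (1E,3E)-dienyl iodide on the spiro core with a C8 1,1-disubstituted alkenylboronate (last C–C bond of the triene).
2. Spiro-cyclopentanol ⇐ nickel-catalysed aldehyde/allene/borylmethylzinc cyclization of a cyclohexane carbaldehyde (C1–C2 bond, both new stereocentres, the trisubstituted alkene and the CH2OH carbon in one step); exocyclic enal ⇐ enol triflate → isopropenyl coupling → 1,4-hydroboration.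
3. (Ra)-Allene ⇐ hydroboration of a vinyl group and palladium-catalysed anti SN2' coupling with an (R)-propargylic carbonate.
4. Cyclohexane with its quaternary carbon ⇐ Ireland–Claisen ring contraction of a 6-alkenyl δ-lactone, then iodolactonization; δ-lactone ⇐ asymmetric vinylogous aldol and conjugate borylation/oxidation.
5. Ring order: δ-lactone (temporary) → cyclohexene → bridged γ-lactone (temporary) → spiro-cyclopentane.

Assumption: the target is the single stereoisomer encoded by the given SMILES; where a chiral catalyst or ligand is named, the enantiomer that delivers the drawn configuration is meant.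

Abbreviations: TBS = tert-butyldimethylsilyl, TES = triethylsilyl, Bpin = 4,4,5,5-tetramethyl-1,3,2-dioxaborolan-2-yl. Spiro compounds carry the target's locants (C1 carbinol carbon, C2 side-chain carbon, C5 spiro carbon, C6 methylcarbinol carbon, C9 oxo/ylidene carbon, C10 propyl-bearing carbon).

**Route**

Step 1
Reactants: 1 pent-4-en-1-ol
Product: 2 tert-butyl(dimethyl)(pent-4-en-1-yloxy)silane
Conditions: t-BuMe2SiCl, imidazole, DMF, 23 °C
Reagents that add atoms: tert-butyl(chloro)dimethylsilane, CC(C)(C)[Si](C)(C)Cl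
Why: Standard silyl ether protection of a primary alcohol, with no stereocentre involved.

Step 2
Reactants: 2 tert-butyl(dimethyl)(pent-4-en-1-yloxy)silane; 3 (2E)-but-2-enal
Product: 4 (2E)-6-(TBSO)hex-2-enal
Conditions: second-generation Hoveyda–Grubbs catalyst (3 mol%), CH2Cl2, 40 °C
Reagents that add atoms: none
Why: Olefin cross-metathesis of a terminal alkene with crotonaldehyde gives the conjugated (E)-enal, driven by loss of propene.

Step 3
Reactants: 5 methyl 3-methylbut-2-enoate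
Product: 6 [(1E)-1-methoxy-3-methylbuta-1,3-dien-1-yl]oxy(trimethyl)silane
Conditions: LiN(i-Pr)2, Me3SiCl, THF, −78 °C
Reagents that add atoms: chlorotrimethylsilane, C[Si](C)(C)Cl
Why: γ-Deprotonation of the unsaturated ester and O-silylation (silyl dienolate formation) give the vinylogous Mukaiyama donor, whose C1 geometry is of no consequence.

Step 4
Reactants: 4 (2E)-6-(TBSO)hex-2-enal; 6 [(1E)-1-methoxy-3-methylbuta-1,3-dien-1-yl]oxy(trimethyl)silane
Product: 8 (6R)-6-[(1E)-5-(TBSO)pent-1-en-1-yl]-4-methyl-5,6-dihydro-2H-pyran-2-one, via copper aldolate 7 (not isolated)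
Conditions: Cu(OTf)2 (10 mol%), (R)-Tol-BINAP (11 mol%), Bu4N[Ph3SiF2] (20 mol%), THF, −78 → 23 °C
Reagents that add atoms: none
Why: Catalytic asymmetric vinylogous Mukaiyama aldol through a chiral copper dienolate, in which γ-attack on the Re face of the enal sets C6 (R) and the (Z)-aldolate lactonises with loss of methoxide.

Step 5
Reactants: 8 (6R)-6-[(1E)-5-(TBSO)pent-1-en-1-yl]-4-methyl-5,6-dihydro-2H-pyran-2-one
Product: 10 (4S,6R)-6-[(1E)-5-(TBSO)pent-1-en-1-yl]-4-hydroxy-4-methyloxan-2-one, via boryl lactone 9 (not isolated)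
Conditions: B2pin2, CuCl (5 mol%), DPEphos (5 mol%), NaOt-Bu (10 mol%), MeOH (2 equiv), THF, 23 °C; then NaBO3·4H2O, THF/H2O, 23 °C
Reagents that add atoms: sodium perborate, [Na+].[O-]OB=O
Why: Copper-catalysed conjugate borylation adds boron anti to the C6 alkenyl group of the half-chair lactone and perborate oxidation proceeds with retention, so the tertiary hydroxyl at C4 (S) is trans to the C6 substituent.

Step 6
Reactants: 10 (4S,6R)-6-[(1E)-5-(TBSO)pent-1-en-1-yl]-4-hydroxy-4-methyloxan-2-one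
Product: 11 (4S,6R)-6-[(1E)-5-(TBSO)pent-1-en-1-yl]-4-methyl-4-(TESO)oxan-2-one
Conditions: Et3SiOTf, 2,6-lutidine, CH2Cl2, −78 → 0 °C
Reagents that add atoms: triethylsilyl trifluoromethanesulfonate, CC[Si](CC)(CC)OS(=O)(=O)C(F)(F)F
Why: Silyl triflate silylation protects the hindered tertiary alcohol and blocks retro-oxa-Michael loss of water.

Step 7
Reactants: 11 (4S,6R)-6-[(1E)-5-(TBSO)pent-1-en-1-yl]-4-methyl-4-(TESO)oxan-2-one; 12 acetaldehyde
Product: 16 (3Z,4S,6R)-6-[(1E)-5-(TBSO)pent-1-en-1-yl]-3-ethylidene-4-methyl-4-(TESO)oxan-2-one, via lithium enolate 13 (not isolated), via lithium aldolate 14 (not isolated), via mesylate 15 (not isolated)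
Conditions: LiN(i-Pr)2, THF, −78 °C; 12; MeSO2Cl, −78 → 0 °C; DBU, 23 °C
Reagents that add atoms: none
Why: Lactone enolate aldol addition followed by mesylation and E1cB elimination (aldol condensation sequence) installs the 3-ethylidene group as a masked vinyl group, the transient stereocentres being destroyed.

Step 8
Reactants: 16 (3Z,4S,6R)-6-[(1E)-5-(TBSO)pent-1-en-1-yl]-3-ethylidene-4-methyl-4-(TESO)oxan-2-one
Product: 19 (1R,2R,6S)-2-[3-(TBSO)propyl]-1-ethenyl-6-methyl-6-(TESO)cyclohex-3-ene-1-carboxylic acid, via silyl ketene acetal 17 (not isolated), via trimethylsilyl ester 18 (not isolated)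
Conditions: LiN(i-Pr)2, Me3SiCl/Et3N, THF/DMPU, −78 °C; toluene, 105 °C; 1 M HCl (aq) work-up
Reagents that add atoms: none
Why: γ-Deprotonation gives the 3-vinyl silyl ketene acetal, which undergoes Ireland–Claisen ring contraction through the boat transition state enforced by the lactone, so the new bond forms on the face of the C6 alkenyl group, the (E)-alkene places the propyl chain cis to the carboxyl, and the carboxyl ends cis to the C–O bond, setting the quaternary C1 (R) and C2 (R).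

Step 9
Reactants: 19 (1R,2R,6S)-2-[3-(TBSO)propyl]-1-ethenyl-6-methyl-6-(TESO)cyclohex-3-ene-1-carboxylic acid
Product: 20 (1R,2S,4S,5S,8S)-8-[3-(TBSO)propyl]-1-ethenyl-4-iodo-2-methyl-2-(TESO)-6-oxabicyclo[3.2.1]octan-7-one
Conditions: I2, NaHCO3, MeCN/H2O, 0 °C, dark
Reagents that add atoms: iodine, II
Why: Iodolactonization, in which the axial carboxylate opens the iodonium ion of the ring alkene at the γ-carbon (5-exo) to give the bridged γ-lactone with trans iodine, while the hindered vinyl group (4-exo only) stays untouched.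

Step 10
Reactants: 20 (1R,2S,4S,5S,8S)-8-[3-(TBSO)propyl]-1-ethenyl-4-iodo-2-methyl-2-(TESO)-6-oxabicyclo[3.2.1]octan-7-one
Product: 21 (1R,2S,5R,8S)-8-[3-(TBSO)propyl]-1-ethenyl-2-methyl-2-(TESO)-6-oxabicyclo[3.2.1]octan-7-one
Conditions: Bu3SnH, AIBN (cat.), toluene, 80 °C
Reagents that add atoms: none
Why: Radical-chain dehalogenation with tin hydride removes iodine without touching a stereocentre, the equatorial vinyl group being out of reach of the C4 radical.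

Step 11
Reactants: 22 2,2-dimethoxyacetaldehyde; 23 ethynyl(trimethyl)silane
Product: 25 rac-1,1-dimethoxy-4-(trimethylsilyl)but-3-yn-2-ol, via lithium acetylide 24 (not isolated)
Conditions: n-BuLi, THF, −78 °C; then 22 (anhydrous), −78 → 0 °C
Reagents that add atoms: none
Why: 1,2-Addition of a lithium acetylide to an aldehyde.

Step 12
Reactants: 25 rac-1,1-dimethoxy-4-(trimethylsilyl)but-3-yn-2-ol
Product: 26 1,1-dimethoxy-4-(trimethylsilyl)but-3-yn-2-one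
Conditions: MnO2, CH2Cl2, 23 °C
Reagents that add atoms: none
Why: MnO2 oxidation of an activated propargylic alcohol to the ynone.

Step 13
Reactants: 26 1,1-dimethoxy-4-(trimethylsilyl)but-3-yn-2-one
Product: 27 (2R)-1,1-dimethoxy-4-(trimethylsilyl)but-3-yn-2-ol
Conditions: RuCl[(S,S)-TsDPEN](p-cymene) (1 mol%), i-PrOH, 23 °C
Reagents that add atoms: none
Why: Noyori asymmetric transfer hydrogenation of an alkynyl ketone, in which the alkyne acts as the π-directing group and hydride delivery sets the (R)-carbinol.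

Step 14
Reactants: 27 (2R)-1,1-dimethoxy-4-(trimethylsilyl)but-3-yn-2-ol
Product: 28 (2R)-1,1-dimethoxybut-3-yn-2-ol
Conditions: K2CO3 (cat.), MeOH, 0 °C
Reagents that add atoms: none
Why: Base-catalysed protodesilylation of the alkynylsilane leaves the stereocentre untouched.

Step 15
Reactants: 28 (2R)-1,1-dimethoxybut-3-yn-2-ol
Product: 29 (2R)-1,1-dimethoxybut-3-yn-2-yl methyl carbonate
Conditions: ClCO2Me, pyridine, DMAP (cat.), CH2Cl2, 0 °C
Reagents that add atoms: methyl chloroformate, COC(=O)Cl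
Why: O-Acylation gives the propargylic carbonate, the leaving group for palladium, with retention at the carbinol carbon.

Step 16
Reactants: 21 (1R,2S,5R,8S)-8-[3-(TBSO)propyl]-1-ethenyl-2-methyl-2-(TESO)-6-oxabicyclo[3.2.1]octan-7-one; 29 (2R)-1,1-dimethoxybut-3-yn-2-yl methyl carbonate
Product: 31 (1R,2S,5R,8S)-8-[3-(TBSO)propyl]-1-[(Ra)-6,6-dimethoxyhexa-3,4-dien-1-yl]-2-methyl-2-(TESO)-6-oxabicyclo[3.2.1]octan-7-one, via alkyl-9-BBN 30 (not isolated)
Conditions: 9-BBN-H, THF, 0 → 23 °C; then 29, Pd(PPh3)4 (5 mol%), THF, 50 °C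
Reagents that add atoms: none
Why: Anti-Markovnikov hydroboration of the vinyl group, then palladium-catalysed cross-coupling of the B-alkyl-9-BBN with the propargylic carbonate (anti SN2' oxidative addition, transmetalation, reductive elimination) transfers the (R)-carbinol centre to the (Ra)-allene axis.

Step 17
Reactants: 31 (1R,2S,5R,8S)-8-[3-(TBSO)propyl]-1-[(Ra)-6,6-dimethoxyhexa-3,4-dien-1-yl]-2-methyl-2-(TESO)-6-oxabicyclo[3.2.1]octan-7-one
Product: 32 [(1S,2S,3R,6S)-2-[3-(TBSO)propyl]-1-[(Ra)-6,6-dimethoxyhexa-3,4-dien-1-yl]-3-hydroxy-6-methyl-6-(TESO)cyclohexyl]methanol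
Conditions: LiAlH4, THF, 0 °C; KNaC4H4O6 (aq) work-up
Reagents that add atoms: none
Why: Hydride reduction of the lactone gives the diol, and the allene, acetal and silyl ethers are inert to it.

Step 18
Reactants: 32 [(1S,2S,3R,6S)-2-[3-(TBSO)propyl]-1-[(Ra)-6,6-dimethoxyhexa-3,4-dien-1-yl]-3-hydroxy-6-methyl-6-(TESO)cyclohexyl]methanol
Product: 33 (1R,2S,6S)-2-[3-(TBSO)propyl]-1-[(Ra)-6,6-dimethoxyhexa-3,4-dien-1-yl]-6-methyl-3-oxo-6-(TESO)cyclohexane-1-carbaldehyde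
Conditions: (COCl)2, Me2SO, CH2Cl2, −78 °C; Et3N, −78 → 0 °C
Reagents that add atoms: none
Why: Swern oxidation activates both hydroxyls at −78 °C before a lactol can form, giving the non-enolisable neopentyl aldehyde and the ketone together.

Step 19
Reactants: 34 chloro(iodo)methane
Product: 37 2-(chloromethyl)-4,4,5,5-tetramethyl-1,3,2-dioxaborolane, via lithium borate 35 (not isolated), via diisopropyl boronate 36 (not isolated)
Conditions: B(Oi-Pr)3, n-BuLi, THF, −78 °C; HCl (Et2O); pinacol, 23 °C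
Reagents that add atoms: triisopropyl borate, CC(C)OB(OC(C)C)OC(C)C; pinacol, CC(C)(O)C(C)(C)O
Why: Iodine–lithium exchange in the presence of the borate traps chloromethyllithium as the ate complex (Matteson-type borylation), and transesterification with pinacol gives the stable boronate.

Step 20
Reactants: 37 2-(chloromethyl)-4,4,5,5-tetramethyl-1,3,2-dioxaborolane
Product: 38 2-(iodomethyl)-4,4,5,5-tetramethyl-1,3,2-dioxaborolane
Conditions: NaI, acetone, 23 °C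
Reagents that add atoms: sodium iodide, [Na+].[I-]
Why: Finkelstein halide exchange driven by precipitation of NaCl.

Step 21
Reactants: 38 2-(iodomethyl)-4,4,5,5-tetramethyl-1,3,2-dioxaborolane
Product: 39 iodo[(4,4,5,5-tetramethyl-1,3,2-dioxaborolan-2-yl)methyl]zinc (LiCl complex in THF)
Conditions: Zn dust, LiCl, THF, 23 °C
Reagents that add atoms: zinc, [Zn]
Why: LiCl-promoted direct insertion of zinc into the C–I bond gives a boron-stabilised alkylzinc reagent that has no β-hydrogen.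

Step 22
Reactants: 33 (1R,2S,6S)-2-[3-(TBSO)propyl]-1-[(Ra)-6,6-dimethoxyhexa-3,4-dien-1-yl]-6-methyl-3-oxo-6-(TESO)cyclohexane-1-carbaldehyde; 39 iodo[(4,4,5,5-tetramethyl-1,3,2-dioxaborolan-2-yl)methyl]zinc (LiCl complex in THF)
Product: 41 (1R,2S,5S,6S,10S)-10-[3-(TBSO)propyl]-1-hydroxy-2-[(2E)-1-hydroxy-4,4-dimethoxybut-2-en-2-yl]-6-methyl-6-(TESO)spiro[4.5]decan-9-one, via allylboronate 40 (not isolated)
Conditions: Ni(cod)2 (15 mol%), 39 (3 equiv), THF, 0 °C; then NaBO3·4H2O, THF/H2O, 23 °C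
Reagents that add atoms: sodium perborate, [Na+].[O-]OB=O
Why: Proposed new method: zerovalent nickel joins the aldehyde and the proximal allene double bond by oxidative cyclization on the allene face anti to the dimethoxymethyl group, giving a cis-fused oxanickelacycle (C1–C2 bond, oxygen and alkenyl cis), then transmetalation of the β-hydrogen-free borylmethylzinc reagent and C(sp2)–C(sp3) reductive elimination place CH2Bpin on the central carbon cis to the alkenyl hydrogen, so the (Ra) axis fixes C2 (S), C1 (R) and the alkene geometry, and perborate converts the allylboronate into the allylic alcohol; the closest known reaction type is the nickel-catalysed alkylative cyclization of allenyl aldehydes with dialkylzincs (methyl transfer), extended here to an α-boryl alkylzinc as a hydroxymethyl equivalent, with the ketone too unreactive to compete.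

Step 23
Reactants: 41 (1R,2S,5S,6S,10S)-10-[3-(TBSO)propyl]-1-hydroxy-2-[(2E)-1-hydroxy-4,4-dimethoxybut-2-en-2-yl]-6-methyl-6-(TESO)spiro[4.5]decan-9-one
Product: 42 (1R,2S,5S,6S,10S)-1-(TBSO)-2-[(2E)-1-(TBSO)-4,4-dimethoxybut-2-en-2-yl]-10-[3-(TBSO)propyl]-6-methyl-6-(TESO)spiro[4.5]decan-9-one
Conditions: t-BuMe2SiCl, imidazole, DMAP (cat.), DMF, 40 °C
Reagents that add atoms: tert-butyl(chloro)dimethylsilane, CC(C)(C)[Si](C)(C)Cl
Why: Silylation of both hydroxyls with the silyl chloride, chosen because silyl triflate/lutidine would cleave the dimethyl acetal.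

Step 24
Reactants: 42 (1R,2S,5S,6S,10S)-1-(TBSO)-2-[(2E)-1-(TBSO)-4,4-dimethoxybut-2-en-2-yl]-10-[3-(TBSO)propyl]-6-methyl-6-(TESO)spiro[4.5]decan-9-one
Product: 44 (1R,2S,5S,6S,10S)-1-(TBSO)-2-[(2E)-1-(TBSO)-4,4-dimethoxybut-2-en-2-yl]-10-[3-(TBSO)propyl]-6-methyl-6-(TESO)spiro[4.5]dec-8-en-9-yl trifluoromethanesulfonate, via potassium enolate 43 (not isolated)
Conditions: KN(SiMe3)2, THF, −78 °C; PhNTf2, −78 → 0 °C
Reagents that add atoms: N-phenylbis(trifluoromethanesulfonimide), O=S(=O)(N(c1ccccc1)S(=O)(=O)C(F)(F)F)C(F)(F)F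
Why: Kinetic deprotonation at the unhindered C8 methylene, not the neopentyl C10 methine, and O-triflation give the C8=C9 enol triflate without touching C10.

Step 25
Reactants: 44 (1R,2S,5S,6S,10S)-1-(TBSO)-2-[(2E)-1-(TBSO)-4,4-dimethoxybut-2-en-2-yl]-10-[3-(TBSO)propyl]-6-methyl-6-(TESO)spiro[4.5]dec-8-en-9-yl trifluoromethanesulfonate; 45 potassium trifluoro(prop-1-en-2-yl)borate
Product: 46 (1R,2S,5S,6S,10R)-1-(TBSO)-2-[(2E)-1-(TBSO)-4,4-dimethoxybut-2-en-2-yl]-10-[3-(TBSO)propyl]-6-methyl-9-(prop-1-en-2-yl)-6-(TESO)spiro[4.5]dec-8-ene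
Conditions: Pd(dppf)Cl2 (5 mol%), Et3N, n-PrOH/H2O, 70 °C
Reagents that add atoms: none
Why: Suzuki–Miyaura coupling of the alkenyl triflate with the alkenyltrifluoroborate builds the 1,3-diene.

Step 26
Reactants: 46 (1R,2S,5S,6S,10R)-1-(TBSO)-2-[(2E)-1-(TBSO)-4,4-dimethoxybut-2-en-2-yl]-10-[3-(TBSO)propyl]-6-methyl-9-(prop-1-en-2-yl)-6-(TESO)spiro[4.5]dec-8-ene
Product: 48 (2E)-2-[(1R,2S,5S,6S,10R)-1-(TBSO)-2-[(2E)-1-(TBSO)-4,4-dimethoxybut-2-en-2-yl]-10-[3-(TBSO)propyl]-6-methyl-6-(TESO)spiro[4.5]decan-9-ylidene]propan-1-ol, via allylboronate 47 (not isolated)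
Conditions: HBpin, Ni(cod)2 (5 mol%), PCy3 (5 mol%), toluene, 23 °C; then NaBO3·4H2O, THF/H2O
Reagents that add atoms: sodium perborate, [Na+].[O-]OB=O
Why: Nickel-catalysed 1,4-hydroboration of the 1,3-diene through its s-cis nickel complex delivers hydrogen to C8 and boron to the terminal CH2, so the two former diene termini end cis on the new tetrasubstituted C9 double bond (CH2B cis to C8, methyl cis to C10), and oxidation with retention gives the (E)-allylic alcohol.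

Step 27
Reactants: 48 (2E)-2-[(1R,2S,5S,6S,10R)-1-(TBSO)-2-[(2E)-1-(TBSO)-4,4-dimethoxybut-2-en-2-yl]-10-[3-(TBSO)propyl]-6-methyl-6-(TESO)spiro[4.5]decan-9-ylidene]propan-1-ol
Product: 49 (2E)-4-(TBSO)-3-[(1R,2S,5S,6S,10R)-1-(TBSO)-10-[3-(TBSO)propyl]-9-[(2E)-1-hydroxypropan-2-ylidene]-6-methyl-6-(TESO)spiro[4.5]decan-2-yl]but-2-enal
Conditions: pyridinium p-toluenesulfonate (10 mol%), acetone/H2O 10:1, 23 °C
Reagents that add atoms: water, O
Why: Mild acid hydrolysis of the allylic dimethyl acetal, which is far more labile than the silyl ethers, unmasks the enal.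

Step 28
Reactants: 49 (2E)-4-(TBSO)-3-[(1R,2S,5S,6S,10R)-1-(TBSO)-10-[3-(TBSO)propyl]-9-[(2E)-1-hydroxypropan-2-ylidene]-6-methyl-6-(TESO)spiro[4.5]decan-2-yl]but-2-enal
Product: 50 (2E)-2-[(1R,2S,5S,6S,10R)-1-(TBSO)-2-[(2E,4E)-1-(TBSO)-5-iodopenta-2,4-dien-2-yl]-10-[3-(TBSO)propyl]-6-methyl-6-(TESO)spiro[4.5]decan-9-ylidene]propan-1-ol
Conditions: CrCl2, CHI3, THF/1,4-dioxane, 0 °C
Reagents that add atoms: iodoform, IC(I)I
Why: Takai olefination with the geminal dichromium reagent converts the only aldehyde into the (E)-alkenyl iodide and tolerates the free allylic alcohol.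

Step 29
Reactants: 50 (2E)-2-[(1R,2S,5S,6S,10R)-1-(TBSO)-2-[(2E,4E)-1-(TBSO)-5-iodopenta-2,4-dien-2-yl]-10-[3-(TBSO)propyl]-6-methyl-6-(TESO)spiro[4.5]decan-9-ylidene]propan-1-ol
Product: 51 (2E)-2-[(1R,2S,5S,6S,10R)-1-(TBSO)-2-[(2E,4E)-1-(TBSO)-5-iodopenta-2,4-dien-2-yl]-10-[3-(TBSO)propyl]-6-methyl-6-(TESO)spiro[4.5]decan-9-ylidene]propanal
Conditions: MnO2, CH2Cl2, 23 °C
Reagents that add atoms: none
Why: MnO2 oxidises the only free (allylic) alcohol to the tetrasubstituted enal while all other oxygens remain silylated.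

Step 30
Reactants: 52 5-bromo-2-methylpent-2-ene; 53 N-methoxy-N-methylacetamide
Product: 55 6-methylhept-5-en-2-one, via Grignard reagent 54 (not isolated)
Conditions: Mg, THF, 23 °C; then 53, 0 °C; H2O work-up
Reagents that add atoms: none
Why: Grignard formation and acylation with a Weinreb amide, whose stable chelate prevents over-addition, give the methyl ketone.

Step 31
Reactants: 55 6-methylhept-5-en-2-one
Product: 57 6-methylhepta-1,5-dien-2-yl trifluoromethanesulfonate, via lithium enolate 56 (not isolated)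
Conditions: LiN(i-Pr)2, THF, −78 °C; PhNTf2, −78 → 0 °C
Reagents that add atoms: N-phenylbis(trifluoromethanesulfonimide), O=S(=O)(N(c1ccccc1)S(=O)(=O)C(F)(F)F)C(F)(F)F
Why: Kinetic enolization on the methyl side and O-triflation give the 1,1-disubstituted alkenyl triflate.

Step 32
Reactants: 57 6-methylhepta-1,5-dien-2-yl trifluoromethanesulfonate
Product: 58 2-(6-methylhepta-1,5-dien-2-yl)-4,4,5,5-tetramethyl-1,3,2-dioxaborolane
Conditions: B2pin2, PdCl2(PPh3)2 (3 mol%), PPh3, KOPh, toluene, 50 °C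
Reagents that add atoms: bis(pinacolato)diboron, CC1(C)OB(OC1(C)C)B1OC(C)(C)C(C)(C)O1
Why: Miyaura borylation of the alkenyl triflate turns the electrophile into the coupling nucleophile.

Step 33
Reactants: 51 (2E)-2-[(1R,2S,5S,6S,10R)-1-(TBSO)-2-[(2E,4E)-1-(TBSO)-5-iodopenta-2,4-dien-2-yl]-10-[3-(TBSO)propyl]-6-methyl-6-(TESO)spiro[4.5]decan-9-ylidene]propanal; 58 2-(6-methylhepta-1,5-dien-2-yl)-4,4,5,5-tetramethyl-1,3,2-dioxaborolane
Product: 59 (2E)-2-[(1R,2S,5S,6S,10R)-1-(TBSO)-2-[(2E,4E)-1-(TBSO)-10-methyl-6-methylideneundeca-2,4,9-trien-2-yl]-10-[3-(TBSO)propyl]-6-methyl-6-(TESO)spiro[4.5]decan-9-ylidene]propanal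
Conditions: Pd(dppf)Cl2 (5 mol%), K3PO4 (aq), THF, 23 °C
Reagents that add atoms: none
Why: Suzuki–Miyaura coupling of the dienyl iodide with the 1,1-disubstituted alkenylboronate forms the last C–C bond of the triene with retention of both alkene geometries.

Step 34
Reactants: 59 (2E)-2-[(1R,2S,5S,6S,10R)-1-(TBSO)-2-[(2E,4E)-1-(TBSO)-10-methyl-6-methylideneundeca-2,4,9-trien-2-yl]-10-[3-(TBSO)propyl]-6-methyl-6-(TESO)spiro[4.5]decan-9-ylidene]propanal
Product: 60 CNP0246965.4, (2E)-2-[(1R,2S,5S,6S,10R)-1,6-dihydroxy-2-[(2E,4E)-1-hydroxy-10-methyl-6-methylideneundeca-2,4,9-trien-2-yl]-10-(3-hydroxypropyl)-6-methylspiro[4.5]decan-9-ylidene]propanal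
Conditions: HF·pyridine, pyridine, THF, 0 → 23 °C
Reagents that add atoms: none
Why: Buffered fluoride cleavage removes the three TBS ethers and the tertiary TES ether without touching the enal, the triene or any stereocentre.

**Compound list**

1 | pent-4-en-1-ol | C=CCCCO | starting material
2 | tert-butyl(dimethyl)(pent-4-en-1-yloxy)silane | C=CCCCO[Si](C)(C)C(C)(C)C | intermediate
3 | (2E)-but-2-enal | C/C=C/C=O | starting material
4 | (2E)-6-(TBSO)hex-2-enal | O=C/C=C/CCCO[Si](C)(C)C(C)(C)C | intermediate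
5 | methyl 3-methylbut-2-enoate | COC(=O)C=C(C)C | starting material
6 | [(1E)-1-methoxy-3-methylbuta-1,3-dien-1-yl]oxy(trimethyl)silane | C=C(C)/C=C(\OC)O[Si](C)(C)C | intermediate
7 | copper aldolate: methyl (2Z,5R,6E)-10-(TBSO)-5-hydroxy-3-methyldeca-2,6-dienoate as its copper alkoxide (drawn as the alcohol) | COC(=O)/C=C(/C)C[C@@H](O)/C=C/CCCO[Si](C)(C)C(C)(C)C | intermediate
8 | (6R)-6-[(1E)-5-(TBSO)pent-1-en-1-yl]-4-methyl-5,6-dihydro-2H-pyran-2-one | CC1=CC(=O)O[C@@H](/C=C/CCCO[Si](C)(C)C(C)(C)C)C1 | intermediate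
9 | boryl lactone: (4R,6R)-6-[(1E)-5-(TBSO)pent-1-en-1-yl]-4-methyl-4-(Bpin)oxan-2-one | C1C(=O)O[C@@H](/C=C/CCCO[Si](C)(C)C(C)(C)C)C[C@]1(C)B2OC(C)(C)C(C)(C)O2 | intermediate
10 | (4S,6R)-6-[(1E)-5-(TBSO)pent-1-en-1-yl]-4-hydroxy-4-methyloxan-2-one | C1C(=O)O[C@@H](/C=C/CCCO[Si](C)(C)C(C)(C)C)C[C@]1(C)O | intermediate
11 | (4S,6R)-6-[(1E)-5-(TBSO)pent-1-en-1-yl]-4-methyl-4-(TESO)oxan-2-one | C1C(=O)O[C@@H](/C=C/CCCO[Si](C)(C)C(C)(C)C)C[C@]1(C)O[Si](CC)(CC)CC | intermediate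
12 | acetaldehyde | CC=O | starting material
13 | lithium enolate of 11 | C1=C(O[Li])O[C@@H](/C=C/CCCO[Si](C)(C)C(C)(C)C)C[C@]1(C)O[Si](CC)(CC)CC | intermediate
14 | lithium aldolate: 3-(1-lithiooxyethyl) derivative of 11 (C3 and carbinol epimers) | CC(O[Li])C1C(=O)O[C@@H](/C=C/CCCO[Si](C)(C)C(C)(C)C)C[C@]1(C)O[Si](CC)(CC)CC | intermediate
15 | mesylate: 3-[1-(methanesulfonyloxy)ethyl] derivative of 11 (C3 and carbinol epimers) | CC(OS(C)(=O)=O)C1C(=O)O[C@@H](/C=C/CCCO[Si](C)(C)C(C)(C)C)C[C@]1(C)O[Si](CC)(CC)CC | intermediate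
16 | (3Z,4S,6R)-6-[(1E)-5-(TBSO)pent-1-en-1-yl]-3-ethylidene-4-methyl-4-(TESO)oxan-2-one | C/C=C1\C(=O)O[C@@H](/C=C/CCCO[Si](C)(C)C(C)(C)C)C[C@]1(C)O[Si](CC)(CC)CC | intermediate
17 | silyl ketene acetal: (4S,6R)-6-[(1E)-5-(TBSO)pent-1-en-1-yl]-3-ethenyl-4-methyl-4-(TESO)-2-(trimethylsilyloxy)-5,6-dihydro-4H-pyran | C=CC1=C(O[Si](C)(C)C)O[C@@H](/C=C/CCCO[Si](C)(C)C(C)(C)C)C[C@]1(C)O[Si](CC)(CC)CC | intermediate
18 | trimethylsilyl ester of 19 | C=C[C@]2([C@H](CCCO[Si](C)(C)C(C)(C)C)C=CC[C@]2(C)O[Si](CC)(CC)CC)C(=O)O[Si](C)(C)C | intermediate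
19 | (1R,2R,6S)-2-[3-(TBSO)propyl]-1-ethenyl-6-methyl-6-(TESO)cyclohex-3-ene-1-carboxylic acid | C=C[C@]2([C@H](CCCO[Si](C)(C)C(C)(C)C)C=CC[C@]2(C)O[Si](CC)(CC)CC)C(=O)O | intermediate
20 | (1R,2S,4S,5S,8S)-8-[3-(TBSO)propyl]-1-ethenyl-4-iodo-2-methyl-2-(TESO)-6-oxabicyclo[3.2.1]octan-7-one | C=C[C@]2([C@H](CCCO[Si](C)(C)C(C)(C)C)[C@H]3[C@@H](I)C[C@]2(C)O[Si](CC)(CC)CC)C(=O)O3 | intermediate
21 | (1R,2S,5R,8S)-8-[3-(TBSO)propyl]-1-ethenyl-2-methyl-2-(TESO)-6-oxabicyclo[3.2.1]octan-7-one | C=C[C@]2([C@H](CCCO[Si](C)(C)C(C)(C)C)[C@H]3CC[C@]2(C)O[Si](CC)(CC)CC)C(=O)O3 | intermediate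
22 | 2,2-dimethoxyacetaldehyde | COC(OC)C=O | starting material
23 | ethynyl(trimethyl)silane | C#C[Si](C)(C)C | starting material
24 | lithium acetylide: lithium (trimethylsilyl)acetylide | [Li]C#C[Si](C)(C)C | intermediate
25 | rac-1,1-dimethoxy-4-(trimethylsilyl)but-3-yn-2-ol | COC(OC)C(O)C#C[Si](C)(C)C | intermediate
26 | 1,1-dimethoxy-4-(trimethylsilyl)but-3-yn-2-one | COC(OC)C(=O)C#C[Si](C)(C)C | intermediate
27 | (2R)-1,1-dimethoxy-4-(trimethylsilyl)but-3-yn-2-ol | C[Si](C)(C)C#C[C@@H](O)C(OC)OC | intermediate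
28 | (2R)-1,1-dimethoxybut-3-yn-2-ol | C#C[C@@H](O)C(OC)OC | intermediate
29 | (2R)-1,1-dimethoxybut-3-yn-2-yl methyl carbonate | C#C[C@@H](OC(=O)OC)C(OC)OC | intermediate
30 | alkyl-9-BBN: 9-{2-[C1 of 21]ethyl}-9-borabicyclo[3.3.1]nonane (vinyl of 21 hydroborated at the terminal carbon) | B1(CC[C@]4([C@H](CCCO[Si](C)(C)C(C)(C)C)[C@H]3CC[C@]4(C)O[Si](CC)(CC)CC)C(=O)O3)C2CCCC1CCC2 | intermediate
31 | (1R,2S,5R,8S)-8-[3-(TBSO)propyl]-1-[(Ra)-6,6-dimethoxyhexa-3,4-dien-1-yl]-2-methyl-2-(TESO)-6-oxabicyclo[3.2.1]octan-7-one | COC(OC)C([H])=[C@]=C([H])CC[C@]2([C@H](CCCO[Si](C)(C)C(C)(C)C)[C@H]3CC[C@]2(C)O[Si](CC)(CC)CC)C(=O)O3 | intermediate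
32 | [(1S,2S,3R,6S)-2-[3-(TBSO)propyl]-1-[(Ra)-6,6-dimethoxyhexa-3,4-dien-1-yl]-3-hydroxy-6-methyl-6-(TESO)cyclohexyl]methanol | COC(OC)C([H])=[C@]=C([H])CC[C@]2([C@H](CCCO[Si](C)(C)C(C)(C)C)[C@H](O)CC[C@]2(C)O[Si](CC)(CC)CC)CO | intermediate
33 | (1R,2S,6S)-2-[3-(TBSO)propyl]-1-[(Ra)-6,6-dimethoxyhexa-3,4-dien-1-yl]-6-methyl-3-oxo-6-(TESO)cyclohexane-1-carbaldehyde | COC(OC)C([H])=[C@]=C([H])CC[C@]2([C@H](CCCO[Si](C)(C)C(C)(C)C)C(=O)CC[C@]2(C)O[Si](CC)(CC)CC)C=O | intermediate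
34 | chloro(iodo)methane | ClCI | starting material
35 | lithium borate: lithium (chloromethyl)tri(propan-2-yloxy)borate | [Li+].ClC[B-](OC(C)C)(OC(C)C)OC(C)C | intermediate
36 | diisopropyl boronate: dipropan-2-yl (chloromethyl)boronate | ClCB(OC(C)C)OC(C)C | intermediate
37 | 2-(chloromethyl)-4,4,5,5-tetramethyl-1,3,2-dioxaborolane | ClCB1OC(C)(C)C(C)(C)O1 | intermediate
38 | 2-(iodomethyl)-4,4,5,5-tetramethyl-1,3,2-dioxaborolane | ICB1OC(C)(C)C(C)(C)O1 | intermediate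
39 | iodo[(4,4,5,5-tetramethyl-1,3,2-dioxaborolan-2-yl)methyl]zinc (LiCl complex in THF) | I[Zn]CB1OC(C)(C)C(C)(C)O1 | intermediate
40 | allylboronate: (1R,2S,5S,6S,10S)-10-[3-(TBSO)propyl]-1-hydroxy-2-[(2Z)-1-(Bpin)-4,4-dimethoxybut-2-en-2-yl]-6-methyl-6-(TESO)spiro[4.5]decan-9-one (formed as its zinc alkoxide) | COC(OC)/C=C(/CB3OC(C)(C)C(C)(C)O3)[C@@H]1CC[C@]2([C@H](CCCO[Si](C)(C)C(C)(C)C)C(=O)CC[C@]2(C)O[Si](CC)(CC)CC)[C@@H]1O | intermediate
41 | (1R,2S,5S,6S,10S)-10-[3-(TBSO)propyl]-1-hydroxy-2-[(2E)-1-hydroxy-4,4-dimethoxybut-2-en-2-yl]-6-methyl-6-(TESO)spiro[4.5]decan-9-one | COC(OC)/C=C(/CO)[C@@H]1CC[C@]2([C@H](CCCO[Si](C)(C)C(C)(C)C)C(=O)CC[C@]2(C)O[Si](CC)(CC)CC)[C@@H]1O | intermediate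
42 | (1R,2S,5S,6S,10S)-1-(TBSO)-2-[(2E)-1-(TBSO)-4,4-dimethoxybut-2-en-2-yl]-10-[3-(TBSO)propyl]-6-methyl-6-(TESO)spiro[4.5]decan-9-one | COC(OC)/C=C(/CO[Si](C)(C)C(C)(C)C)[C@@H]1CC[C@]2([C@H](CCCO[Si](C)(C)C(C)(C)C)C(=O)CC[C@]2(C)O[Si](CC)(CC)CC)[C@@H]1O[Si](C)(C)C(C)(C)C | intermediate
43 | potassium enolate of 42 (C8=C9 enolate) | COC(OC)/C=C(/CO[Si](C)(C)C(C)(C)C)[C@@H]1CC[C@]2([C@H](CCCO[Si](C)(C)C(C)(C)C)C(O[K])=CC[C@]2(C)O[Si](CC)(CC)CC)[C@@H]1O[Si](C)(C)C(C)(C)C | intermediate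
44 | (1R,2S,5S,6S,10S)-1-(TBSO)-2-[(2E)-1-(TBSO)-4,4-dimethoxybut-2-en-2-yl]-10-[3-(TBSO)propyl]-6-methyl-6-(TESO)spiro[4.5]dec-8-en-9-yl trifluoromethanesulfonate | COC(OC)/C=C(/CO[Si](C)(C)C(C)(C)C)[C@@H]1CC[C@]2([C@H](CCCO[Si](C)(C)C(C)(C)C)C(OS(=O)(=O)C(F)(F)F)=CC[C@]2(C)O[Si](CC)(CC)CC)[C@@H]1O[Si](C)(C)C(C)(C)C | intermediate
45 | potassium trifluoro(prop-1-en-2-yl)borate | [K+].C=C(C)[B-](F)(F)F | starting material
46 | (1R,2S,5S,6S,10R)-1-(TBSO)-2-[(2E)-1-(TBSO)-4,4-dimethoxybut-2-en-2-yl]-10-[3-(TBSO)propyl]-6-methyl-9-(prop-1-en-2-yl)-6-(TESO)spiro[4.5]dec-8-ene | COC(OC)/C=C(/CO[Si](C)(C)C(C)(C)C)[C@@H]1CC[C@]2([C@H](CCCO[Si](C)(C)C(C)(C)C)C(C(C)=C)=CC[C@]2(C)O[Si](CC)(CC)CC)[C@@H]1O[Si](C)(C)C(C)(C)C | intermediate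
47 | allylboronate: the (E)-9-[1-(Bpin)propan-2-ylidene] analogue of 48 (CH2Bpin in place of CH2OH) | COC(OC)/C=C(/CO[Si](C)(C)C(C)(C)C)[C@@H]1CC[C@]2([C@H](CCCO[Si](C)(C)C(C)(C)C)/C(=C(\C)CB3OC(C)(C)C(C)(C)O3)CC[C@]2(C)O[Si](CC)(CC)CC)[C@@H]1O[Si](C)(C)C(C)(C)C | intermediate
48 | (2E)-2-[(1R,2S,5S,6S,10R)-1-(TBSO)-2-[(2E)-1-(TBSO)-4,4-dimethoxybut-2-en-2-yl]-10-[3-(TBSO)propyl]-6-methyl-6-(TESO)spiro[4.5]decan-9-ylidene]propan-1-ol | COC(OC)/C=C(/CO[Si](C)(C)C(C)(C)C)[C@@H]1CC[C@]2([C@H](CCCO[Si](C)(C)C(C)(C)C)/C(=C(\C)CO)CC[C@]2(C)O[Si](CC)(CC)CC)[C@@H]1O[Si](C)(C)C(C)(C)C | intermediate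
49 | (2E)-4-(TBSO)-3-[(1R,2S,5S,6S,10R)-1-(TBSO)-10-[3-(TBSO)propyl]-9-[(2E)-1-hydroxypropan-2-ylidene]-6-methyl-6-(TESO)spiro[4.5]decan-2-yl]but-2-enal | O=C/C=C(/CO[Si](C)(C)C(C)(C)C)[C@@H]1CC[C@]2([C@H](CCCO[Si](C)(C)C(C)(C)C)/C(=C(\C)CO)CC[C@]2(C)O[Si](CC)(CC)CC)[C@@H]1O[Si](C)(C)C(C)(C)C | intermediate
50 | (2E)-2-[(1R,2S,5S,6S,10R)-1-(TBSO)-2-[(2E,4E)-1-(TBSO)-5-iodopenta-2,4-dien-2-yl]-10-[3-(TBSO)propyl]-6-methyl-6-(TESO)spiro[4.5]decan-9-ylidene]propan-1-ol | I/C=C/C=C(/CO[Si](C)(C)C(C)(C)C)[C@@H]1CC[C@]2([C@H](CCCO[Si](C)(C)C(C)(C)C)/C(=C(\C)CO)CC[C@]2(C)O[Si](CC)(CC)CC)[C@@H]1O[Si](C)(C)C(C)(C)C | intermediate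
51 | (2E)-2-[(1R,2S,5S,6S,10R)-1-(TBSO)-2-[(2E,4E)-1-(TBSO)-5-iodopenta-2,4-dien-2-yl]-10-[3-(TBSO)propyl]-6-methyl-6-(TESO)spiro[4.5]decan-9-ylidene]propanal | I/C=C/C=C(/CO[Si](C)(C)C(C)(C)C)[C@@H]1CC[C@]2([C@H](CCCO[Si](C)(C)C(C)(C)C)/C(=C(\C)C=O)CC[C@]2(C)O[Si](CC)(CC)CC)[C@@H]1O[Si](C)(C)C(C)(C)C | intermediate
52 | 5-bromo-2-methylpent-2-ene | CC(C)=CCCBr | starting material
53 | N-methoxy-N-methylacetamide | CC(=O)N(C)OC | starting material
54 | Grignard reagent: bromo(4-methylpent-3-en-1-yl)magnesium | CC(C)=CCC[Mg]Br | intermediate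
55 | 6-methylhept-5-en-2-one | CC(=O)CCC=C(C)C | intermediate
56 | lithium enolate: lithium 6-methylhepta-1,5-dien-2-olate | C=C(O[Li])CCC=C(C)C | intermediate
57 | 6-methylhepta-1,5-dien-2-yl trifluoromethanesulfonate | C=C(OS(=O)(=O)C(F)(F)F)CCC=C(C)C | intermediate
58 | 2-(6-methylhepta-1,5-dien-2-yl)-4,4,5,5-tetramethyl-1,3,2-dioxaborolane | C=C(B1OC(C)(C)C(C)(C)O1)CCC=C(C)C | intermediate
59 | (2E)-2-[(1R,2S,5S,6S,10R)-1-(TBSO)-2-[(2E,4E)-1-(TBSO)-10-methyl-6-methylideneundeca-2,4,9-trien-2-yl]-10-[3-(TBSO)propyl]-6-methyl-6-(TESO)spiro[4.5]decan-9-ylidene]propanal | C=C(/C=C/C=C(/CO[Si](C)(C)C(C)(C)C)[C@@H]1CC[C@]2([C@H](CCCO[Si](C)(C)C(C)(C)C)/C(=C(\C)C=O)CC[C@]2(C)O[Si](CC)(CC)CC)[C@@H]1O[Si](C)(C)C(C)(C)C)CCC=C(C)C | intermediate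
60 | CNP0246965.4, (2E)-2-[(1R,2S,5S,6S,10R)-1,6-dihydroxy-2-[(2E,4E)-1-hydroxy-10-methyl-6-methylideneundeca-2,4,9-trien-2-yl]-10-(3-hydroxypropyl)-6-methylspiro[4.5]decan-9-ylidene]propanal | C=C(/C=C/C=C(/CO)[C@@H]1CC[C@]2([C@H](CCCO)/C(=C(\C)C=O)CC[C@]2(C)O)[C@@H]1O)CCC=C(C)C | target

**Totals and risk**

Total step count: 34.
Longest linear sequence: 22 steps (steps 1, 2, 4–10, 16–18, 22–29, 33, 34); 22/34 ≈ 0.65.

Three steps most likely to fail:

Step 8 (lactone-enolate Claisen ring contraction). The tetrasubstituted ketene acetal must form two adjacent fully substituted carbons through a strained boat transition state, and β-elimination of the silyloxy group competes. The fallback forms the quaternary centre after the ring contraction and sets out from 11. The same LiN(i-Pr)2/Me3SiCl, toluene 105 °C and mild acid sequence on the unhindered 3-unsubstituted lactone gives (1R,2R,6S)-2-[3-(TBSO)propyl]-6-methyl-6-(TESO)cyclohex-3-ene-1-carboxylic acid F1. Me3SiCHN2 in MeOH/toluene gives its methyl ester F2. LiN(i-Pr)2 then acetaldehyde at −78 °C attacks the exocyclic ester enolate anti to the axial C2 chain and to the silyloxy group, giving the 1-(1-hydroxyethyl) ester F3 with the quaternary centre in the configuration of 19. Burgess reagent dehydrates it towards the only available β-hydrogens to the vinyl ester F4. Me3SnOH in 1,2-dichloroethane at 80 °C cleaves the hindered methyl ester, and the route comes back at 19.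

Step 22 (the proposed nickel-catalysed borylmethylative cyclization). Transmetalation of the α-boryl alkylzinc, the hindered neopentyl aldehyde, or allylboration of unreacted aldehyde by the product may defeat it. The fallback uses the known methylative version and sets out from 33. Ni(cod)2 (cat.), ZnMe2 and Ti(Oi-Pr)4 in THF at 0 °C give, with the same stereochemical course, (1R,2S,5S,6S,10S)-10-[3-(TBSO)propyl]-2-[(2Z)-4,4-dimethoxybut-2-en-2-yl]-1-hydroxy-6-methyl-6-(TESO)spiro[4.5]decan-9-one F5. SeO2 (cat.) with t-BuOOH in CH2Cl2 then oxidises the methyl group on the disubstituted alkene carbon, which is the one trans to the acetal-bearing substituent, to the primary allylic alcohol, and the route comes back at 41.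

Step 26 (nickel-catalysed 1,4-hydroboration of a hindered 1,2,3-trisubstituted diene). The diene may not reach the s-cis nickel complex, or 1,2-addition may compete, which would lose control of the tetrasubstituted alkene. The fallback replaces steps 24–26 and sets out from 42. CH2=C(CH3)MgBr with CeCl3 in THF at −78 °C adds to the ketone to give the tertiary allylic alcohol (1R,2S,5S,6S,10S)-1-(TBSO)-2-[(2E)-1-(TBSO)-4,4-dimethoxybut-2-en-2-yl]-10-[3-(TBSO)propyl]-9-hydroxy-6-methyl-9-(prop-1-en-2-yl)-6-(TESO)spiro[4.5]decane F6 (C9 epimers). NaOAc-buffered [C5H5NH][CrO3Cl] in CH2Cl2 effects Babler–Dauben oxidative 1,3-transposition to the enal (2E)-2-[(1R,2S,5S,6S,10R)-1-(TBSO)-2-[(2E)-1-(TBSO)-4,4-dimethoxybut-2-en-2-yl]-10-[3-(TBSO)propyl]-6-methyl-6-(TESO)spiro[4.5]decan-9-ylidene]propanal F7; the E isomer is separated and the Z isomer is re-equilibrated with catalytic I2 under light. NaBH4 with CeCl3·7H2O in MeOH at 0 °C reduces the enal, and the route comes back at 48.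

Further compounds
F1 | step 8 | (1R,2R,6S)-2-[3-(TBSO)propyl]-6-methyl-6-(TESO)cyclohex-3-ene-1-carboxylic acid | [C@H]2([C@H](CCCO[Si](C)(C)C(C)(C)C)C=CC[C@]2(C)O[Si](CC)(CC)CC)C(=O)O
F2 | step 8 | methyl (1R,2R,6S)-2-[3-(TBSO)propyl]-6-methyl-6-(TESO)cyclohex-3-ene-1-carboxylate | [C@H]2([C@H](CCCO[Si](C)(C)C(C)(C)C)C=CC[C@]2(C)O[Si](CC)(CC)CC)C(=O)OC
F3 | step 8 | methyl (1S,2R,6S)-2-[3-(TBSO)propyl]-1-(1-hydroxyethyl)-6-methyl-6-(TESO)cyclohex-3-ene-1-carboxylate (carbinol epimers) | CC(O)[C@]2([C@H](CCCO[Si](C)(C)C(C)(C)C)C=CC[C@]2(C)O[Si](CC)(CC)CC)C(=O)OC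
F4 | step 8 | methyl (1R,2R,6S)-2-[3-(TBSO)propyl]-1-ethenyl-6-methyl-6-(TESO)cyclohex-3-ene-1-carboxylate | C=C[C@]2([C@H](CCCO[Si](C)(C)C(C)(C)C)C=CC[C@]2(C)O[Si](CC)(CC)CC)C(=O)OC
F5 | step 22 | (1R,2S,5S,6S,10S)-10-[3-(TBSO)propyl]-2-[(2Z)-4,4-dimethoxybut-2-en-2-yl]-1-hydroxy-6-methyl-6-(TESO)spiro[4.5]decan-9-one | COC(OC)/C=C(/C)[C@@H]1CC[C@]2([C@H](CCCO[Si](C)(C)C(C)(C)C)C(=O)CC[C@]2(C)O[Si](CC)(CC)CC)[C@@H]1O
F6 | step 26 | (1R,2S,5S,6S,10S)-1-(TBSO)-2-[(2E)-1-(TBSO)-4,4-dimethoxybut-2-en-2-yl]-10-[3-(TBSO)propyl]-9-hydroxy-6-methyl-9-(prop-1-en-2-yl)-6-(TESO)spiro[4.5]decane (C9 epimers) | COC(OC)/C=C(/CO[Si](C)(C)C(C)(C)C)[C@@H]1CC[C@]2([C@H](CCCO[Si](C)(C)C(C)(C)C)C(O)(C(C)=C)CC[C@]2(C)O[Si](CC)(CC)CC)[C@@H]1O[Si](C)(C)C(C)(C)C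
F7 | step 26 | (2E)-2-[(1R,2S,5S,6S,10R)-1-(TBSO)-2-[(2E)-1-(TBSO)-4,4-dimethoxybut-2-en-2-yl]-10-[3-(TBSO)propyl]-6-methyl-6-(TESO)spiro[4.5]decan-9-ylidene]propanal | COC(OC)/C=C(/CO[Si](C)(C)C(C)(C)C)[C@@H]1CC[C@]2([C@H](CCCO[Si](C)(C)C(C)(C)C)/C(=C(\C)C=O)CC[C@]2(C)O[Si](CC)(CC)CC)[C@@H]1O[Si](C)(C)C(C)(C)C
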